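## Analysis of the target

Atom labels used throughout: ring A is C1 (OMe), C2, C3 (pyran oxygen), C4, C5, C6; C7 is the indane CH2; C8 and C9 are the ring-fusion CH carbons (C9 on C5); C10 carries the catechol ring B; C11 is CMe2; C12=C13 and C14 (CMe2) complete the pyran.

The target is a tetracycle. Ring A is fused on one side to a 2,2-dimethyl-2H-pyran and on the other to a cyclopentane (C5, C6, C7, C8, C9) that shares its C8–C9 bond with a cyclobutane (C8, C9, C10, C11). The three stereocentres C8, C9 and C10 are contiguous on the four-membered ring: C8 and C9 are cis-fused, and ring B on C10 is trans to ring A on C9 (C8 S, C9 R, C10 S). C11 is quaternary and sits between C8 and C10. The sensitive groups are the free catechol (oxidation), the chromene double bond (acid, hydrogenation, electrophiles) and the strained ring with two benzylic carbons, which a cation or radical at C7 or C9 could open. The synthesis is hard because the cyclobutane is fully substituted, and because C7 on C8 must be cis to ring A, the less stable arrangement as long as the five-membered ring is open. The strategy rests on one feature: C8 carries a single one-carbon branch (C7) and is bonded to the quaternary C11. That is the pattern left by a Wolff ring contraction of a 2-diazocyclopentanone in which C7 was the carbonyl carbon and C11 the migrating atom. The cyclobutane can therefore be drawn from a trans-3,4-diaryl cyclopentanone, which is much easier to assemble.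

## Retrosynthetic reasoning

**28 back to 27 and 26.** The chromene double bond is taken back to a C12 silyl ether and the catechol to its dibenzyl ether. The alkene cannot live through hydrogenolysis, bromination or an organolithium, so it is unveiled last by loss of the silyloxy group from 27. The benzyl groups are removed one step earlier (26 to 27), while C12 is still saturated.

**26 back to 24, 23 and 22.** The C6–C7 bond is cut. C6 is the only free position next to C5, so the regiochemistry of the closure is fixed by geometry. The bond is formed by an anionic cycloalkylation: an aryllithium at C6 (25, from bromide 24) displaces a sulfonate at C7. A cationic closure was set aside because a positive charge at C7 would lie beside the cyclobutane and any acid would ionise the C12–O bond. The bromine at C6 comes from electrophilic bromination of 22 (giving 23), and the sulfonate from the primary alcohol.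

**22 back to 21.** The CH2OH group on C8 is the reduced carboxyl group. The reduction has to keep the configuration at C8, which a hydride reduction of the free acid does.

**21 back to 19 (key disconnection).** The C8–C11 bond is cut and C11 is re-attached to C7, which turns the cyclobutane acid into the 2-diazocyclopentanone 19. This trades a strained ring with three stereocentres for a five-membered ketone with two, in the favoured trans arrangement. C7 arrives as a carboxyl carbon on C8, which is what the indane closure needs. The forward reaction has to contract the ring (through ketene 20) and set C8 with the carboxyl cis to ring A.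

**19 back to 17.** The diazo group goes back to the C8 methylene of ketone 17 (through the acyl ketone 18). C8 is the only enolisable position because C11 is quaternary. For the same reason ring A must not carry a ketone at C12 at this stage. Its methylene would compete for base, and its carbonyl would sit five atoms from the C8 enolate, inviting an aldol closure. C12 is therefore carried as a silyl ether.

**17 back to 16 and 8.** The C5–C9 bond is cut. Ring A, with its pyran ring and substitution pattern complete, is added as boronate 8 to enone 16. The ring B group on the neighbouring carbon should direct the new aryl group trans. This is the convergent step.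

**16 back to 14, 13, 12, 9 and 10.** The enone comes from ketone 14 by dehydrogenation through silyl enol ether 15. The C10 stereocentre of 14 comes from asymmetric hydrogenation of alkene 13. Alkene 13 comes from addition of aryllithium 11 (made from bromide 9) to the symmetrical dione 10, then dehydration of 12. The dione supplies the gem-dimethyl carbon and the future C7 carbonyl.

**8 back to 7, 6, 5, 4, 3, 1 and 2.** The boronate comes from triflate 7, and the silyl ether from reduction of chromanone 5 (6, then 7). The chromanone ring is built from the symmetrical triol 1 and acid 2. In 3 the two phenols differ by chelation to the carbonyl, so O-methylation at C1 (4) and triflation at C5 (5) are regiochemically unambiguous.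

## Alternatives that were turned down

**Alternative 1: palladium annulation of a ring A triflate, a cyclobutene and carbon monoxide.**
- Disconnection: C5–C9, C7–C8 and C6–C7 at once, so that tetracycle A1 falls apart into the chromene triflate A2, cyclobutene A3 and carbon monoxide A4.
- Forward key step: A2 adds oxidatively to zerovalent palladium. The aryl–palladium bond adds syn across C8=C9 of A3 on the face away from ring B. A4 inserts into the C8–palladium bond (no syn β-hydrogen is available). The acyl-palladium then closes onto C6.
- For it: it is the most convergent plan. Syn addition gives the cis ring fusion and the approach anti to ring B gives the trans C9/C10 relationship. The chromene is present from the start.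
- Against it:
  - Nothing in A3 directs the aryl group to C9 over C8. One alkene carbon is flanked by the quaternary C11 and the other by the aryl-bearing C10, so regioisomers are to be expected.
  - A3, a strained single-enantiomer cyclobutene, is the hard part of the molecule moved elsewhere and needs its own synthesis.
  - The alkyl-palladium may close onto C6 before taking up A4.
  - A1 still has a ketone at C7. Removing it beside an acid-labile chromene and acetal protecting groups needs conditions the rest of the molecule tolerates poorly.
- Comparison: it is stronger on convergence and on steps to the ring system. The chosen route offers a migration with no regiochemical choice, a precursor whose stereocentres come from well-understood reactions, and a C7 that is reduced to CH2 before any acid-sensitive group appears.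

**Alternative 2: triyne cyclotrimerisation forming ring A, the indane ring and the pyran.**
- Disconnection: C1–C2, C3–C4 and C5–C6 of ring A, which opens A5 to triyne A6, whose three alkynes hang from a preformed cyclobutane.
- Forward key step: a cationic monovalent rhodium–bisphosphine catalyst joins the tethered alkynes into ring A. The three-atom tether C7–C8–C9 becomes the cyclopentane and the four-atom tether C12–C13–C14–O the pyran.
- For it: three rings close in one step. The tethers dictate the substitution pattern, C7 is already CH2, and no benzylic cation appears. A5 is the C12 epimer of 26, so its endgame is as short as the chosen one and needs neither bromination nor an organolithium.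
- Against it: the cyclobutane stereotriad must exist before the key step, so the real problem is left to a separate stereocontrolled synthesis with two different alkynyl arms. Two of the alkynes are alkynyl ethers, which are laborious to make and thermally labile. The linear sequence to A6 is long.
- Comparison: it is stronger in the last stage. The chosen strategy uses its key step to make the cyclobutane itself, which this plan does not address.

**Alternative 3: Diels–Alder benzannulation on a bicycloheptenone.**
- Disconnection: C1–C6 and C4–C5 of ring A, taking indanone A7 back to the α-bromo enone A8 and the oxygenated diene A9.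
- Forward key step: the nucleophilic diene terminus C4 bonds to the enone β-carbon C5 and the ketene-acetal carbon C1 to the bromine-bearing C6. Three eliminations then aromatise the adduct.
- For it: the polarity of A9 fixes the substitution pattern of ring A. The prenyl group at C4 is a classical chromene precursor. A8 could in principle come from an enone–alkene photocycloaddition.
- Against it:
  - A8 is needed as one enantiomer and one diastereomer, and a photocycloaddition with a trisubstituted styrene would give regio- and stereoisomer mixtures.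
  - The diene terminus that must bond to C5 carries the prenyl chain, and C5 lies beside the ring-fusion carbon C9, so the cycloaddition is hindered at both ends.
  - A7 still needs deoxygenation at C7 and an oxidative chromene closure in the presence of several benzylic C–H bonds.
- Comparison: it is equal on ring A regiochemistry, which the chosen route obtains from the symmetry of 1 and chelation in 3. It is weaker on the cyclobutane and on the oxidation level of C7.

Key step: step 13

Assumption: the configuration at C12 of the silyl ether has no consequence, since C12 becomes sp2 in step 19. It is fixed as R only so that every intermediate is a single diastereomer.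

## Route

Step 1
Reactants: 1 phloroglucinol; 2 3-methylbut-2-enoic acid
Product: 3 5,7-dihydroxy-2,2-dimethylchroman-4-one
Conditions: P2O5/MeSO3H, 70 °C
Reagents that add atoms: none
Why: Friedel–Crafts acylation of the symmetrical triol by the activated acid, then oxa-Michael closure of a neighbouring phenol onto the enone, should give the chromanone; the symmetry of 1 removes any regiochemical question.

Step 2
Reactants: 3 5,7-dihydroxy-2,2-dimethylchroman-4-one
Product: 4 5-hydroxy-7-methoxy-2,2-dimethylchroman-4-one
Conditions: MeI (1.1 equiv), K2CO3, acetone, reflux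
Reagents that add atoms: iodomethane, CI
Why: Williamson methylation; the C5 hydroxyl is held in a hydrogen bond to the carbonyl and is far less nucleophilic, so the C7 hydroxyl (future C1 methoxy) should react selectively.

Step 3
Reactants: 4 5-hydroxy-7-methoxy-2,2-dimethylchroman-4-one
Product: 5 7-methoxy-2,2-dimethyl-4-oxochroman-5-yl trifluoromethanesulfonate
Conditions: Tf2O, pyridine, CH2Cl2, 0 °C
Reagents that add atoms: trifluoromethanesulfonic anhydride, O=S(=O)(OS(=O)(=O)C(F)(F)F)C(F)(F)F
Why: O-sulfonylation of the remaining chelated phenol with a strong electrophile turns the future C5 into a cross-coupling site.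

Step 4
Reactants: 5 7-methoxy-2,2-dimethyl-4-oxochroman-5-yl trifluoromethanesulfonate
Product: 6 (4R)-4-hydroxy-7-methoxy-2,2-dimethylchroman-5-yl trifluoromethanesulfonate
Conditions: (S)-Me-CBS (10 mol %), BH3·SMe2, THF, 0 °C
Reagents that add atoms: none
Why: Corey–Bakshi–Shibata reduction with the aryl flank as the large group should give the 4R alcohol (C12); it removes the enolisable ketone of ring A, and the aryl triflate is inert to borane.

Step 5
Reactants: 6 (4R)-4-hydroxy-7-methoxy-2,2-dimethylchroman-5-yl trifluoromethanesulfonate
Product: 7 (4R)-4-(tert-butyldimethylsilyloxy)-7-methoxy-2,2-dimethylchroman-5-yl trifluoromethanesulfonate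
Conditions: TBSCl, imidazole, DMF, 40 °C
Reagents that add atoms: tert-butyldimethylsilyl chloride, CC(C)(C)[Si](C)(C)Cl
Why: Silylation under basic, non-ionising conditions protects the benzylic alcohol against base, light and hydride in the steps that follow.

Step 6
Reactants: 7 (4R)-4-(tert-butyldimethylsilyloxy)-7-methoxy-2,2-dimethylchroman-5-yl trifluoromethanesulfonate
Product: 8 (4R)-4-(tert-butyldimethylsilyloxy)-7-methoxy-2,2-dimethyl-5-(4,4,5,5-tetramethyl-1,3,2-dioxaborolan-2-yl)chromane
Conditions: B2pin2, PdCl2(dppf) (5 mol %), KOAc, dioxane, 90 °C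
Reagents that add atoms: bis(pinacolato)diboron, CC1(C)OB(OC1(C)C)B1OC(C)(C)C(C)(C)O1
Why: Miyaura borylation of an aryl triflate; oxidative addition to zerovalent palladium, acetate-assisted transmetalation and reductive elimination should give the ring A boronate.

Step 7
Reactants: 9 4-bromo-1,2-bis(benzyloxy)benzene; 10 2,2-dimethylcyclopentane-1,3-dione
Product: 12 rac-3-[3,4-bis(benzyloxy)phenyl]-3-hydroxy-2,2-dimethylcyclopentan-1-one, via aryllithium 11 (not isolated)
Conditions: n-BuLi, THF, −78 °C; then 10 (1.2 equiv), −78 °C; AcOH quench at −78 °C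
Reagents that add atoms: none
Why: Bromine–lithium exchange and 1,2-addition to one carbonyl of the symmetrical dione; excess dione, low temperature and a cold acidic quench should limit double addition and retro-aldol opening of the alkoxide.

Step 8
Reactants: 12 rac-3-[3,4-bis(benzyloxy)phenyl]-3-hydroxy-2,2-dimethylcyclopentan-1-one
Product: 13 3-[3,4-bis(benzyloxy)phenyl]-2,2-dimethylcyclopent-3-en-1-one
Conditions: p-TsOH·H2O (5 mol %), toluene, 50 °C
Reagents that add atoms: none
Why: E1 dehydration through the benzylic cation para to a benzyloxy group; the only β-hydrogens are on C4 (C2 is quaternary), so a single alkene should form.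

Step 9
Reactants: 13 3-[3,4-bis(benzyloxy)phenyl]-2,2-dimethylcyclopent-3-en-1-one
Product: 14 (3R)-3-[3,4-bis(benzyloxy)phenyl]-2,2-dimethylcyclopentan-1-one
Conditions: H2 (50 bar), [Ir(cod)(tBu-PHOX)][B(3,5-(CF3)2C6H3)4] (1 mol %; ligand enantiomer that gives the R ketone), CH2Cl2, rt
Reagents that add atoms: none
Why: Iridium-catalysed asymmetric hydrogenation of a cyclic trisubstituted aryl alkene sets C10 by catalyst control; the homogeneous catalyst should leave the benzyl ethers and the ketone untouched.

Step 10
Reactants: 14 (3R)-3-[3,4-bis(benzyloxy)phenyl]-2,2-dimethylcyclopentan-1-one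
Product: 16 (4R)-4-[3,4-bis(benzyloxy)phenyl]-5,5-dimethylcyclopent-2-en-1-one, via silyl enol ether 15 (not isolated)
Conditions: LiN(i-Pr)2, Me3SiCl, THF, −78 °C; then Pd(OAc)2 (1.05 equiv), MeCN, rt
Reagents that add atoms: none
Why: Saegusa–Ito dehydrogenation; only C5 can be enolised, so one silyl enol ether forms, and the base-free palladium oxidation should leave the γ stereocentre untouched.

Step 11
Reactants: 16 (4R)-4-[3,4-bis(benzyloxy)phenyl]-5,5-dimethylcyclopent-2-en-1-one; 8 (4R)-4-(tert-butyldimethylsilyloxy)-7-methoxy-2,2-dimethyl-5-(4,4,5,5-tetramethyl-1,3,2-dioxaborolan-2-yl)chromane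
Product: 17 (3R,4R)-3-[3,4-bis(benzyloxy)phenyl]-4-[(4R)-4-(tert-butyldimethylsilyloxy)-7-methoxy-2,2-dimethylchroman-5-yl]-2,2-dimethylcyclopentan-1-one
Conditions: [Rh(OH)(cod)]2 (3 mol %), KOH (0.1 equiv), dioxane/H2O 10:1, 40 °C
Reagents that add atoms: none
Why: Hayashi–Miyaura conjugate addition; the aryl-rhodium species should add to the enone face opposite ring B on the adjacent carbon, setting C9 trans to C10 and forming C5–C9.

Step 12
Reactants: 17 (3R,4R)-3-[3,4-bis(benzyloxy)phenyl]-4-[(4R)-4-(tert-butyldimethylsilyloxy)-7-methoxy-2,2-dimethylchroman-5-yl]-2,2-dimethylcyclopentan-1-one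
Product: 19 (3R,4R)-3-[3,4-bis(benzyloxy)phenyl]-4-[(4R)-4-(tert-butyldimethylsilyloxy)-7-methoxy-2,2-dimethylchroman-5-yl]-5-diazo-2,2-dimethylcyclopentan-1-one, via trifluoroacetyl ketone 18 (not isolated)
Conditions: LiN(SiMe3)2, THF, −78 °C; CF3CO2CH2CF3; then 4-acetamidobenzenesulfonyl azide, Et3N, H2O, MeCN, rt
Reagents that add atoms: 4-acetamidobenzenesulfonyl azide, CC(=O)Nc1ccc(cc1)S(=O)(=O)N=[N+]=[N-]
Why: Deacylative Regitz-type diazo transfer; C8 is the only enolisable position of 17 (C11 is quaternary and ring A carries no carbonyl), so acylation and diazo transfer should be regiospecific.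

Step 13
Reactants: 19 (3R,4R)-3-[3,4-bis(benzyloxy)phenyl]-4-[(4R)-4-(tert-butyldimethylsilyloxy)-7-methoxy-2,2-dimethylchroman-5-yl]-5-diazo-2,2-dimethylcyclopentan-1-one
Product: 21 (1S,3S,4S)-3-[3,4-bis(benzyloxy)phenyl]-4-[(4R)-4-(tert-butyldimethylsilyloxy)-7-methoxy-2,2-dimethylchroman-5-yl]-2,2-dimethylcyclobutane-1-carboxylic acid, via ketene 20 (not isolated)
Conditions: hν (365 nm), THF/H2O 4:1, rt
Reagents that add atoms: water, O
Why: Excitation of the diazo ketone, held s-cis by the ring, expels dinitrogen with concerted 1,2-shift of C11 from the carbonyl carbon C7 to C8, giving cyclobutylidene ketene 20; water adds to C7 and the resulting enol is protonated at C8. The closest known reaction type is the photochemical Wolff ring contraction of 2-diazocyclopentanones to cyclobutanecarboxylic acids, as in the contraction of ring D of steroidal 16-diazo-17-ketones, where a quaternary carbon also migrates. The four-membered ring is closed by this 1,2-alkyl shift inside the existing five-membered ring, a ring contraction and not an end-on cyclisation, and C8–C11 is the one new skeletal bond. C11 is the only substituent on the carbonyl carbon, so there is no choice of migrating group; C9 and C10 take no part and keep their configuration, and C11 is not stereogenic. The new stereocentre C8 is set when the enol is protonated: ring A on the neighbouring C9 screens the lower face, so the proton should arrive anti to ring A and leave the carboxyl cis to ring A, the kinetically formed, less stable epimer. The step needs the rearrangement to outrun 1,2-hydride shift from C9 and O–H insertion of a free carbene; the locked s-cis geometry, which favours the concerted path from the excited singlet, and the use of light without a metal catalyst should secure this. It also needs that facial preference at C8, which ring B across the ring at C10 opposes, so the work-up is kept neutral and cold to avoid epimerising the acid.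

Step 14
Reactants: 21 (1S,3S,4S)-3-[3,4-bis(benzyloxy)phenyl]-4-[(4R)-4-(tert-butyldimethylsilyloxy)-7-methoxy-2,2-dimethylchroman-5-yl]-2,2-dimethylcyclobutane-1-carboxylic acid
Product: 22 [(1S,3S,4S)-3-[3,4-bis(benzyloxy)phenyl]-4-[(4R)-4-(tert-butyldimethylsilyloxy)-7-methoxy-2,2-dimethylchroman-5-yl]-2,2-dimethylcyclobutyl]methanol
Conditions: BH3·SMe2, THF, 0 °C to rt
Reagents that add atoms: none
Why: Borane reduces the free acid through an acyloxyborane without enolisation, so C8 should keep its configuration; the silyl and benzyl ethers are inert.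

Step 15
Reactants: 22 [(1S,3S,4S)-3-[3,4-bis(benzyloxy)phenyl]-4-[(4R)-4-(tert-butyldimethylsilyloxy)-7-methoxy-2,2-dimethylchroman-5-yl]-2,2-dimethylcyclobutyl]methanol
Product: 23 [(1S,3S,4S)-3-[3,4-bis(benzyloxy)phenyl]-4-[(4R)-6-bromo-4-(tert-butyldimethylsilyloxy)-7-methoxy-2,2-dimethylchroman-5-yl]-2,2-dimethylcyclobutyl]methanol
Conditions: NBS (1.0 equiv), MeCN, −20 °C, dark
Reagents that add atoms: N-bromosuccinimide, O=C1CCC(=O)N1Br
Why: Electrophilic aromatic bromination; ring A is by far the most electron-rich arene, and C6 (ortho to the methoxy group, para to the pyran oxygen) should react before C2, which lies between two oxygens, and long before ring B.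

Step 16
Reactants: 23 [(1S,3S,4S)-3-[3,4-bis(benzyloxy)phenyl]-4-[(4R)-6-bromo-4-(tert-butyldimethylsilyloxy)-7-methoxy-2,2-dimethylchroman-5-yl]-2,2-dimethylcyclobutyl]methanol
Product: 24 [(1S,3S,4S)-3-[3,4-bis(benzyloxy)phenyl]-4-[(4R)-6-bromo-4-(tert-butyldimethylsilyloxy)-7-methoxy-2,2-dimethylchroman-5-yl]-2,2-dimethylcyclobutyl]methyl 4-methylbenzenesulfonate
Conditions: TsCl, Et3N, DMAP (cat.), CH2Cl2, rt
Reagents that add atoms: 4-methylbenzenesulfonyl chloride, Cc1ccc(cc1)S(Cl)(=O)=O
Why: Sulfonylation of the primary alcohol under basic conditions makes C7 an electrophile without any ionisation at C12.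

Step 17
Reactants: 24 [(1S,3S,4S)-3-[3,4-bis(benzyloxy)phenyl]-4-[(4R)-6-bromo-4-(tert-butyldimethylsilyloxy)-7-methoxy-2,2-dimethylchroman-5-yl]-2,2-dimethylcyclobutyl]methyl 4-methylbenzenesulfonate
Product: 26 tetracyclic indane (C8 S; C9 R; C10 S; C12 R) with the C12 silyl ether and the dibenzyl-protected catechol, via aryllithium 25 (not isolated)
Conditions: t-BuLi (2.1 equiv), THF, −78 °C, then 0 °C
Reagents that add atoms: none
Why: Parham cyclisation; bromine–lithium exchange at C6 is faster than any attack on the sulfonate, and the aryllithium then displaces the tosylate at C7 in a 5-exo-tet closure that the cis arrangement of C7 and ring A allows. No cation forms, so the cyclobutane and the C12 silyl ether should be untouched.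

Step 18
Reactants: 26 tetracyclic indane with the C12 silyl ether and the dibenzyl-protected catechol
Product: 27 tetracyclic indane (C8 S; C9 R; C10 S; C12 R) with the C12 silyl ether and the free catechol
Conditions: H2 (1 atm), Pd/C (10 %), EtOAc, rt
Reagents that add atoms: none
Why: Hydrogenolysis of the two aryl benzyl ethers; in neutral ethyl acetate the hindered benzylic silyl ether should survive, and no alkene is yet present.

Step 19
Reactants: 27 tetracyclic indane with the C12 silyl ether and the free catechol
Product: 28 target CNP0207533.1 (C8 S; C9 R; C10 S)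
Conditions: p-TsOH·H2O (0.1 equiv), toluene, 60 °C
Reagents that add atoms: none
Why: Acid-catalysed E1 elimination; the C12 silyl ether ionises to a benzylic cation stabilised by the ortho pyran oxygen and the para methoxy group, and loss of a C13 proton (the only β-hydrogens) should give the chromene, as in the classical dehydration of chroman-4-ols.

## Compound list

1 | phloroglucinol | Oc1cc(O)cc(O)c1 | starting material
2 | 3-methylbut-2-enoic acid | CC(C)=CC(=O)O | starting material
3 | 5,7-dihydroxy-2,2-dimethylchroman-4-one | CC1(C)CC(=O)c2c(O)cc(O)cc2O1 | intermediate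
4 | 5-hydroxy-7-methoxy-2,2-dimethylchroman-4-one | COc1cc(O)c2C(=O)CC(C)(C)Oc2c1 | intermediate
5 | 7-methoxy-2,2-dimethyl-4-oxochroman-5-yl trifluoromethanesulfonate | COc1cc(OS(=O)(=O)C(F)(F)F)c2C(=O)CC(C)(C)Oc2c1 | intermediate
6 | (4R)-4-hydroxy-7-methoxy-2,2-dimethylchroman-5-yl trifluoromethanesulfonate | COc1cc(OS(=O)(=O)C(F)(F)F)c2[C@H](O)CC(C)(C)Oc2c1 | intermediate
7 | (4R)-4-(tert-butyldimethylsilyloxy)-7-methoxy-2,2-dimethylchroman-5-yl trifluoromethanesulfonate | COc1cc(OS(=O)(=O)C(F)(F)F)c2[C@H](O[Si](C)(C)C(C)(C)C)CC(C)(C)Oc2c1 | intermediate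
8 | (4R)-4-(tert-butyldimethylsilyloxy)-7-methoxy-2,2-dimethyl-5-(4,4,5,5-tetramethyl-1,3,2-dioxaborolan-2-yl)chromane | COc1cc(B3OC(C)(C)C(C)(C)O3)c2[C@H](O[Si](C)(C)C(C)(C)C)CC(C)(C)Oc2c1 | intermediate
9 | 4-bromo-1,2-bis(benzyloxy)benzene | Brc1ccc(OCc2ccccc2)c(OCc2ccccc2)c1 | starting material
10 | 2,2-dimethylcyclopentane-1,3-dione | CC1(C)C(=O)CCC1=O | starting material
11 | 3,4-bis(benzyloxy)phenyllithium | [Li]c1ccc(OCc2ccccc2)c(OCc2ccccc2)c1 | intermediate
12 | rac-3-[3,4-bis(benzyloxy)phenyl]-3-hydroxy-2,2-dimethylcyclopentan-1-one | CC1(C)C(=O)CCC1(O)c1ccc(OCc2ccccc2)c(OCc2ccccc2)c1 | intermediate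
13 | 3-[3,4-bis(benzyloxy)phenyl]-2,2-dimethylcyclopent-3-en-1-one | CC1(C)C(=O)CC=C1c1ccc(OCc2ccccc2)c(OCc2ccccc2)c1 | intermediate
14 | (3R)-3-[3,4-bis(benzyloxy)phenyl]-2,2-dimethylcyclopentan-1-one | O=C1CC[C@H](c2ccc(OCc3ccccc3)c(OCc3ccccc3)c2)C1(C)C | intermediate
15 | {[(4R)-4-[3,4-bis(benzyloxy)phenyl]-5,5-dimethylcyclopent-1-en-1-yl]oxy}trimethylsilane | C[Si](C)(C)OC1=CC[C@H](c2ccc(OCc3ccccc3)c(OCc3ccccc3)c2)C1(C)C | intermediate
16 | (4R)-4-[3,4-bis(benzyloxy)phenyl]-5,5-dimethylcyclopent-2-en-1-one | O=C1C=C[C@H](c2ccc(OCc3ccccc3)c(OCc3ccccc3)c2)C1(C)C | intermediate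
17 | (3R,4R)-3-[3,4-bis(benzyloxy)phenyl]-4-[(4R)-4-(tert-butyldimethylsilyloxy)-7-methoxy-2,2-dimethylchroman-5-yl]-2,2-dimethylcyclopentan-1-one | O=C1C[C@@H](c2cc(OC)cc3OC(C)(C)C[C@@H](O[Si](C)(C)C(C)(C)C)c23)[C@H](c2ccc(OCc3ccccc3)c(OCc3ccccc3)c2)C1(C)C | intermediate
18 | 5-(trifluoroacetyl) derivative of 17 (enolised 1,3-diketone, C5 not assigned) | O=C1C(C(=O)C(F)(F)F)[C@@H](c2cc(OC)cc3OC(C)(C)C[C@@H](O[Si](C)(C)C(C)(C)C)c23)[C@H](c2ccc(OCc3ccccc3)c(OCc3ccccc3)c2)C1(C)C | intermediate
19 | (3R,4R)-3-[3,4-bis(benzyloxy)phenyl]-4-[(4R)-4-(tert-butyldimethylsilyloxy)-7-methoxy-2,2-dimethylchroman-5-yl]-5-diazo-2,2-dimethylcyclopentan-1-one | [N-]=[N+]=C1C(=O)C(C)(C)[C@@H](c2ccc(OCc3ccccc3)c(OCc3ccccc3)c2)[C@@H]1c1cc(OC)cc2OC(C)(C)C[C@@H](O[Si](C)(C)C(C)(C)C)c12 | intermediate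
20 | cyclobutylidene ketene from 19 (C=C=O on C8) | O=C=C1[C@@H](c2cc(OC)cc3OC(C)(C)C[C@@H](O[Si](C)(C)C(C)(C)C)c23)[C@H](c2ccc(OCc3ccccc3)c(OCc3ccccc3)c2)C1(C)C | intermediate
21 | (1S,3S,4S)-3-[3,4-bis(benzyloxy)phenyl]-4-[(4R)-4-(tert-butyldimethylsilyloxy)-7-methoxy-2,2-dimethylchroman-5-yl]-2,2-dimethylcyclobutane-1-carboxylic acid | OC(=O)[C@H]1[C@@H](c2cc(OC)cc3OC(C)(C)C[C@@H](O[Si](C)(C)C(C)(C)C)c23)[C@H](c2ccc(OCc3ccccc3)c(OCc3ccccc3)c2)C1(C)C | intermediate
22 | [(1S,3S,4S)-3-[3,4-bis(benzyloxy)phenyl]-4-[(4R)-4-(tert-butyldimethylsilyloxy)-7-methoxy-2,2-dimethylchroman-5-yl]-2,2-dimethylcyclobutyl]methanol | OC[C@H]1[C@@H](c2cc(OC)cc3OC(C)(C)C[C@@H](O[Si](C)(C)C(C)(C)C)c23)[C@H](c2ccc(OCc3ccccc3)c(OCc3ccccc3)c2)C1(C)C | intermediate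
23 | 6-bromo derivative of 22 (bromine on C6 of ring A) | OC[C@H]1[C@@H](c2c(Br)c(OC)cc3OC(C)(C)C[C@@H](O[Si](C)(C)C(C)(C)C)c23)[C@H](c2ccc(OCc3ccccc3)c(OCc3ccccc3)c2)C1(C)C | intermediate
24 | 4-methylbenzenesulfonate of 23 | Cc1ccc(cc1)S(=O)(=O)OC[C@H]1[C@@H](c2c(Br)c(OC)cc3OC(C)(C)C[C@@H](O[Si](C)(C)C(C)(C)C)c23)[C@H](c2ccc(OCc3ccccc3)c(OCc3ccccc3)c2)C1(C)C | intermediate
25 | aryllithium from 24 (lithium on C6) | Cc1ccc(cc1)S(=O)(=O)OC[C@H]1[C@@H](c2c([Li])c(OC)cc3OC(C)(C)C[C@@H](O[Si](C)(C)C(C)(C)C)c23)[C@H](c2ccc(OCc3ccccc3)c(OCc3ccccc3)c2)C1(C)C | intermediate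
26 | tetracyclic indane, C12 silyl ether (12R), catechol as dibenzyl ether (C8 S, C9 R, C10 S) | COc1cc2c(c3c1C[C@H]1[C@@H]3[C@H](c3ccc(OCc4ccccc4)c(OCc4ccccc4)c3)C1(C)C)[C@H](O[Si](C)(C)C(C)(C)C)CC(C)(C)O2 | intermediate
27 | tetracyclic indane, C12 silyl ether (12R), free catechol (C8 S, C9 R, C10 S) | COc1cc2c(c3c1C[C@H]1[C@@H]3[C@H](c3ccc(O)c(O)c3)C1(C)C)[C@H](O[Si](C)(C)C(C)(C)C)CC(C)(C)O2 | intermediate
28 | CNP0207533.1 (C8 S, C9 R, C10 S) | COc1cc2c(c3c1C[C@H]1[C@@H]3[C@H](c3ccc(O)c(O)c3)C1(C)C)C=CC(C)(C)O2 | target

## Step count and least certain steps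

Total step count: 19. Longest linear sequence: 15 steps (steps 1 to 6, then 11 to 19, from phloroglucinol).

**Step 13 (key step).**
- What may go wrong: poor facial selectivity in the protonation at C8. Ring B on C10 lies on the face the proton must use and opposes the screening by ring A. Part of the excited diazo ketone may also be diverted into hydride shift from C9 or O–H insertion. C8 cannot be corrected after step 14, so wrong-epimer material would be lost at step 17.
- Fallback: it sets out from 21, taken together with its C8 epimer F1, and returns at 28.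
  - BH3·SMe2 gives 22 and its epimer F2.
  - Bu4NF frees the C12 hydroxyl to give diol F3.
  - Dess–Martin periodinane oxidises both alcohols to keto aldehyde F4.
  - CF3CO2H with a slight excess of Et3SiH at 0 °C closes C6–C7 by reductive Friedel–Crafts alkylation to the tetracyclic chromanone F5. The aldehyde epimerises at C8 through its enol, and only the epimer with the formyl group cis to ring A can reach C6, so both epimers should drain into the cis-fused product.
  - H2 over Pd/C gives catechol F6, NaBH4 gives chromanol F7, and catalytic p-TsOH dehydrates F7 to 28.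
- This detour also avoids the bromination and the organolithium closure (steps 15 to 17), should the regiochemistry of step 15 disappoint.

**Step 9.**
- What may go wrong: insufficient discrimination of the alkene faces. The double bond is flanked by a quaternary carbon and carries no strongly coordinating group.
- Fallback: it sets out from 10 and returns at 14, replacing catalyst control by a stereochemical relay.
  - Desymmetrising monoreduction of 10 (baker's yeast or a Corey–Bakshi–Shibata reduction) gives hydroxy ketone F8.
  - Two equivalents of 11 add to the remaining carbonyl to give diol F9.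
  - Acid dehydration of the tertiary benzylic alcohol gives homoallylic alcohol F10.
  - Hydroxyl-directed hydrogenation with [Ir(cod)(PCy3)(py)]PF6 delivers hydrogen on the face of the hydroxyl group and sets C10, giving F11.
  - Dess–Martin oxidation gives 14.

**Step 11.**
- What may go wrong: protodeboronation of the hindered, electron-rich boronate may outrun insertion, and base may deprotonate 16 at the γ position (racemisation or drift back to 13).
- Fallback: it sets out from 7 and 16 and returns at 17 without new compounds. A reductive Heck hydroarylation (Pd(OAc)2, dppp, Et3N, HCO2H, DMF, 70 °C) joins the two. Triflate 7 adds oxidatively to zerovalent palladium, syn carbopalladation occurs anti to ring B, and formate reduces the palladium enolate, which has no syn β-hydrogen. No boron species is involved.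

**Step 7.**
- What may go wrong: retro-aldol opening of the lithium alkoxide of 12, enolisation of 10 by 11, or double addition.
- Fallback: it sets out from 10 and returns at 13, bypassing 12 and step 8. KN(SiMe3)2 and PhNTf2 give enol triflate F12. Suzuki coupling with boronic acid F13 (Pd(PPh3)4, aqueous K2CO3, DME) gives 13 directly.

## Further compounds

F1 | step 13 | (1R,3S,4S) epimer of acid 21 (carboxyl trans to ring A) | OC(=O)[C@@H]1[C@@H](c2cc(OC)cc3OC(C)(C)C[C@@H](O[Si](C)(C)C(C)(C)C)c23)[C@H](c2ccc(OCc3ccccc3)c(OCc3ccccc3)c2)C1(C)C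
F2 | step 13 | C8 epimer of alcohol 22 | OC[C@@H]1[C@@H](c2cc(OC)cc3OC(C)(C)C[C@@H](O[Si](C)(C)C(C)(C)C)c23)[C@H](c2ccc(OCc3ccccc3)c(OCc3ccccc3)c2)C1(C)C
F3 | step 13 | diol with free C12 hydroxyl and C7 hydroxyl (both C8 epimers) | OCC1[C@@H](c2cc(OC)cc3OC(C)(C)C[C@@H](O)c23)[C@H](c2ccc(OCc3ccccc3)c(OCc3ccccc3)c2)C1(C)C
F4 | step 13 | keto aldehyde: cyclobutanecarbaldehyde with the chroman-4-one on C9 (both C8 epimers) | O=CC1[C@@H](c2cc(OC)cc3OC(C)(C)CC(=O)c23)[C@H](c2ccc(OCc3ccccc3)c(OCc3ccccc3)c2)C1(C)C
F5 | step 13 | tetracyclic chromanone, catechol as dibenzyl ether | COc1cc2c(c3c1C[C@H]1[C@@H]3[C@H](c3ccc(OCc4ccccc4)c(OCc4ccccc4)c3)C1(C)C)C(=O)CC(C)(C)O2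
F6 | step 13 | tetracyclic chromanone, free catechol | COc1cc2c(c3c1C[C@H]1[C@@H]3[C@H](c3ccc(O)c(O)c3)C1(C)C)C(=O)CC(C)(C)O2
F7 | step 13 | tetracyclic chroman-4-ol, free catechol (C12 epimers) | COc1cc2c(c3c1C[C@H]1[C@@H]3[C@H](c3ccc(O)c(O)c3)C1(C)C)C(O)CC(C)(C)O2
F8 | step 9 | (3S)-3-hydroxy-2,2-dimethylcyclopentan-1-one | O[C@H]1CCC(=O)C1(C)C
F9 | step 9 | (1S)-3-[3,4-bis(benzyloxy)phenyl]-2,2-dimethylcyclopentane-1,3-diol (C3 epimers) | O[C@H]1CCC(O)(c2ccc(OCc3ccccc3)c(OCc3ccccc3)c2)C1(C)C
F10 | step 9 | (1S)-3-[3,4-bis(benzyloxy)phenyl]-2,2-dimethylcyclopent-3-en-1-ol | O[C@H]1CC=C(c2ccc(OCc3ccccc3)c(OCc3ccccc3)c2)C1(C)C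
F11 | step 9 | (1S,3R)-3-[3,4-bis(benzyloxy)phenyl]-2,2-dimethylcyclopentan-1-ol | O[C@H]1CC[C@H](c2ccc(OCc3ccccc3)c(OCc3ccccc3)c2)C1(C)C
F0 | step 11 | none | none
F12 | step 7 | 5,5-dimethyl-4-oxocyclopent-1-en-1-yl trifluoromethanesulfonate | CC1(C)C(=O)CC=C1OS(=O)(=O)C(F)(F)F
F13 | step 7 | [3,4-bis(benzyloxy)phenyl]boronic acid | OB(O)c1ccc(OCc2ccccc2)c(OCc2ccccc2)c1
A1 | alternative 1 | C7-oxo tetracycle with chromene, catechol as bis(methoxymethyl) ether | COc1cc2c(c3c1C(=O)[C@H]1[C@@H]3[C@H](c3ccc(OCOC)c(OCOC)c3)C1(C)C)C=CC(C)(C)O2
A2 | alternative 1 | 7-methoxy-2,2-dimethyl-2H-chromen-5-yl trifluoromethanesulfonate | COc1cc(OS(=O)(=O)C(F)(F)F)c2C=CC(C)(C)Oc2c1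
A3 | alternative 1 | (4S)-4-[3,4-bis(methoxymethoxy)phenyl]-3,3-dimethylcyclobut-1-ene | C1=C[C@H](c2ccc(OCOC)c(OCOC)c2)C1(C)C
A4 | alternative 1 | carbon monoxide | [C-]#[O+]
A5 | alternative 2 | tetracyclic indane with C12 silyl ether (12S) and dibenzyl-protected catechol | COc1cc2c(c3c1C[C@H]1[C@@H]3[C@H](c3ccc(OCc4ccccc4)c(OCc4ccccc4)c3)C1(C)C)[C@@H](O[Si](C)(C)C(C)(C)C)CC(C)(C)O2
A6 | alternative 2 | triyne: cyclobutane bearing a 3-methoxyprop-2-ynyl arm on C8 and an alkynyl chain ending in an ethynyl ether on C9 | COC#CC[C@H]1[C@@H](C#C[C@@H](O[Si](C)(C)C(C)(C)C)CC(C)(C)OC#C)[C@H](c2ccc(OCc3ccccc3)c(OCc3ccccc3)c2)C1(C)C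
A7 | alternative 3 | tricyclic indanone with completed ring A and ortho-prenyl phenol | COc1cc(O)c(CC=C(C)C)c2c1C(=O)[C@H]1[C@@H]2[C@H](c2ccc(OCc3ccccc3)c(OCc3ccccc3)c2)C1(C)C
A8 | alternative 3 | 3-bromo-6-[3,4-bis(benzyloxy)phenyl]-7,7-dimethylbicyclo[3.2.0]hept-3-en-2-one (configuration as in the SMILES) | O=C1C(Br)=C[C@H]2[C@H](c3ccc(OCc4ccccc4)c(OCc4ccccc4)c3)C(C)(C)[C@@H]12
A9 | alternative 3 | 1,1-dimethoxy-7-methyl-3-(trimethylsilyloxy)octa-1,3,6-triene | COC(OC)=CC(O[Si](C)(C)C)=CCC=C(C)C
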